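- beta: G 36 mM (fed, over 15 min); J 108 mM; L 72 mM; the very flask that is asked about, followed so far
- flask: G 36 mM (fed, over 15 min); J 108 mM; L 72.0 mM; time 40 min

- beta (time / min: X / %, D / %, G / %): 0.667: 0, 0, 1; 2.00: 4, 0, 7; 3.00: 12, 0, 8; 5.00: 17, 1, 9; 8.00: 38, 3, 13

(each reading ± 1.5 percentage points)

- amounts and yields of L count Q too
- given per volume of solution although it is solid: Q
- steps thought possible: G + J -> L + E; E + J -> L + X; Q <-> L; X <-> D
- percentages count the whole charge, also what has not yet gone in

- concentration of X at 40 min, in mM
- concentration of D at 40 min, in mM
- concentration of J at 40 min, in mM

72.0 mM of J is what the G of this flask can take up, at two J per G, first to E and then to X, and 108 mM of J is charged, which makes G the limiting reagent. So I carry one number: the J margin, the J charge less two J for every G charged, 36.0 mM.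

Turn the question round. For J to end anywhere but at this margin, the flask needs one of two things: a margin below zero, or exchanges too slow for the time. The margin here is positive. As for speed, at 8.00 min the feed has delivered 53.3% of the G, and X, D and G together read 54.0%, so within their scatter these readings leave little room for E. The rise of X and D from 5.00 min to 8.00 min, set against the G present, gives G a reading of 0.995 min for its half-life at the J of those minutes, and 25.0 min follow the feed, a wide enough gap to allow for the slower uptake as J falls. I therefore expect J at the margin. I commit to no split between X and D, since D reads 3% with a scatter of 1.5 percentage points.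

The forecast gives X 19.5 mM, D 16.3 mM and J 36.2 mM, saying of X “it has about 30 min to convert, leaving about half”.

The flask gives X 26.3 mM, D 9.67 mM and J 36.0 mM.

    G + J → L + E (k = 8.00 /M/min)
    E + J → L + X (k = 15.0 /M/min)
    Q ⇌ L, rate k3*(cs3 - [L]) while solid is left; crystals form when [L] > cs3 (solubility = 15.0 mM, k = 29.0 /min)
    X ⇌ D (K = 0.570, k = 0.0170 /min)

J in this flask stands on the margin of 36.0 mM, while X lies above the forecast and D below it. X in this flask falls short of the G charged through its exchange with D, both ways: the run without that step holds X at 36.0 mM, against 26.3 mM with it. The neighbour charged with 140 mM of G has a margin of −172 mM, below zero, and it ends with J at 1.50 × 10⁻¹⁰ mM and 55.9% of its G unreacted.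

(The runs are simulated on assumed constants.)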